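**Retrosynthetic overview**

1. Target ⇒ cross-metathesis at C6′=C7′ (vinyl → 2-methylprop-1-enyl) as the last step, because this electron-rich allylic-alcohol olefin would be oxidised before C2′=C3′ by any electrophilic or hydroxyl-directed epoxidation.
2. Epoxide ring (third and last ring formed) ⇒ direct oxygen-atom transfer to the Z-C2′=C3′ olefin of the assembled 7-O-alkenyl coumarin, as in the presumed biosynthetic tailoring of the neryl-type ether; a chiral dioxirane sets C2′ and C3′ together.
3. Aryl ether C7–O–C1′ ⇒ Mitsunobu union of 7-hydroxy-8-methoxycoumarin with a (2Z,5S)-1,5-diol, the chemical counterpart of O-prenyl transfer.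
4. Coumarin pyranone ring (second ring formed) ⇒ E→Z isomerisation and lactonisation of an ortho-hydroxycinnamate from a Wittig reaction, the ring closure of coumarin biosynthesis.
5. Diol ⇒ (6S)-6-vinyl-4-methyl-5,6-dihydropyran-2-one (temporary ring, formed first; it sets C5′ and locks the Z-olefin) ⇒ asymmetric vinylogous aldol of a senecioate silyl dienolate with acrolein.

Assumption: the SMILES is read as the (2′S,3′R,5′S) isomer with a cis (neryl-type) epoxide, so the C2′=C3′ olefin precursor must be Z (side-chain locants C1′ = OCH2 to C7′ = CMe2); 2,4-dihydroxy-3-methoxybenzaldehyde is taken as a purchasable building block.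

**Route**

Step 1
Reactants: 1 ethyl 3-methylbut-2-enoate
Product: 2 1-ethoxy-3-methyl-1-(trimethylsilyloxy)buta-1,3-diene
Conditions: LiN(i-Pr)2 (commercial solution), THF, −78 °C; then Me3SiCl, −78 °C → rt; distil
Reagents that add atoms: chlorotrimethylsilane, C[Si](C)(C)Cl
Why: Kinetic γ-deprotonation of the senecioate followed by O-silylation of the extended enolate (silyl dienol ether formation) is standard, and no stereocentre is formed.

Step 2
Reactants: 2 1-ethoxy-3-methyl-1-(trimethylsilyloxy)buta-1,3-diene; 3 acrolein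
Product: 5 (6S)-6-ethenyl-4-methyl-5,6-dihydro-2H-pyran-2-one, via silyl aldol adduct 4 (not isolated)
Conditions: Cu(OTf)2 (10 mol%), (S)-Tol-BINAP (11 mol%), Bu4N[Ph3SiF2] (20 mol%), THF, −40 °C → rt
Reagents that add atoms: none
Why: Catalytic asymmetric vinylogous Mukaiyama aldol reaction with in-flask lactonisation, in which fluoride passes the dienolate from silicon to the Tol-BINAP-bound monovalent copper, the copper dienolate adds through its γ-carbon to one face of acrolein to set C6 as S (the ligand antipode is the one that gives 6S, to be confirmed by Mosher ester analysis of 6), and only the Z-enoate adduct can close onto the ester, so the ring also fixes the future C2′=C3′ olefin as Z.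

Step 3
Reactants: 5 (6S)-6-ethenyl-4-methyl-5,6-dihydro-2H-pyran-2-one
Product: 6 (2Z,5S)-3-methylhepta-2,6-diene-1,5-diol
Conditions: i-Bu2AlH (3 equiv), CH2Cl2, −78 → 0 °C; aq. Rochelle salt
Reagents that add atoms: none
Why: Exhaustive 1,2-hydride reduction of the unsaturated lactone through the lactol opens the ring to the allylic diol, leaving the Z geometry, the vinyl group and the C5 stereocentre untouched.

Step 4
Reactants: 7 2,4-dihydroxy-3-methoxybenzaldehyde; 8 ethyl (triphenylphosphoranylidene)acetate
Product: 11 7-hydroxy-8-methoxy-2H-chromen-2-one (hydrangetin), via E-cinnamate ester 9 (not isolated), via Z-cinnamate ester 10 (not isolated)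
Conditions: PhNEt2, reflux (215 °C), 4 h
Reagents that add atoms: none
Why: Wittig olefination gives the ortho-hydroxycinnamate, whose thermal E→Z isomerisation and lactonisation (the two events that close the pyranone ring in coumarin biosynthesis) give the coumarin, with the 4-OH of the aldehyde becoming the free 7-OH and no stereocentre involved.

Step 5
Reactants: 6 (2Z,5S)-3-methylhepta-2,6-diene-1,5-diol; 11 7-hydroxy-8-methoxy-2H-chromen-2-one
Product: 12 7-{[(2Z,5S)-5-hydroxy-3-methylhepta-2,6-dien-1-yl]oxy}-8-methoxy-2H-chromen-2-one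
Conditions: PPh3 (1.2 equiv), DIAD (1.2 equiv, slow addition), THF, 0 °C → rt
Reagents that add atoms: none
Why: Mitsunobu etherification, in which the acidic 7-OH (pKa about 8) displaces the oxyphosphonium of the unhindered primary allylic alcohol in an SN2 reaction faster than the secondary carbinol is activated or a dihydropyran closes, so the Z-olefin and the 5S carbinol are carried through unchanged.

Step 6
Reactants: 12 7-{[(2Z,5S)-5-hydroxy-3-methylhepta-2,6-dien-1-yl]oxy}-8-methoxy-2H-chromen-2-one
Product: 13 7-{[(2S,3R)-3-[(2S)-2-hydroxybut-3-en-1-yl]-3-methyloxiran-2-yl]methoxy}-8-methoxy-2H-chromen-2-one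
Conditions: ent-Shi ketone (30 mol%; the enantiomer of the fructose-derived 1,2:4,5-di-O-isopropylidene ketone), KHSO5 (as Oxone, 1.5 equiv), K2CO3, Bu4NHSO4 (cat.), MeCN–dimethoxymethane/aq. Na2B4O7–Na2EDTA buffer (pH 10.5), 0 °C; NaH2PO4 work-up to pH 6
Reagents that add atoms: potassium peroxymonosulfate (KHSO5, the active salt of Oxone), [K+].[O-]S(=O)(=O)OO
Why: Shi asymmetric epoxidation, in which the chiral dioxirane oxidises the only nucleophilic olefin present (trisubstituted C2′=C3′; the vinyl group that stands in for the 2-methylprop-1-enyl group, the coumarin C3=C4 bond and the arene are far less reactive) through a spiro transition state with the olefinic hydrogen in the hindered quadrant, which with this ketone enantiomer gives 2′S and hence 3′R from the Z geometry, independently of the remote 5′S centre (dr of about 9:1 or better expected, minor isomer removed by chromatography).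

Step 7
Reactants: 13 7-{[(2S,3R)-3-[(2S)-2-hydroxybut-3-en-1-yl]-3-methyloxiran-2-yl]methoxy}-8-methoxy-2H-chromen-2-one; 14 2-methylbut-2-ene
Product: 15 7-{[(2S,3R)-3-[(2S)-2-hydroxy-4-methylpent-3-en-1-yl]-3-methyloxiran-2-yl]methoxy}-8-methoxy-2H-chromen-2-one
Conditions: second-generation Grubbs catalyst (H2IMes)(PCy3)Cl2Ru=CHPh (5 mol%), 14 as co-solvent (large excess), CH2Cl2, 40 °C, 1,4-benzoquinone (10 mol%)
Reagents that add atoms: none
Why: Olefin cross-metathesis of the terminal vinyl carbinol with excess 2-methylbut-2-ene exchanges =CH2 for =C(CH3)2 with loss of propene, while the trisubstituted epoxide, the coumarin double bond and all three stereocentres are untouched and the descriptor at C5′ stays S.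

**Compound list**

1 | ethyl 3-methylbut-2-enoate | CCOC(=O)C=C(C)C | starting material
2 | 1-ethoxy-3-methyl-1-(trimethylsilyloxy)buta-1,3-diene (E/Z mixture at C1) | CCOC(O[Si](C)(C)C)=CC(C)=C | intermediate
3 | acrolein (prop-2-enal) | C=CC=O | starting material
4 | ethyl (2Z,5S)-3-methyl-5-(trimethylsilyloxy)hepta-2,6-dienoate (not isolated) | CCOC(=O)/C=C(C)\C[C@H](O[Si](C)(C)C)C=C | intermediate
5 | (6S)-6-ethenyl-4-methyl-5,6-dihydro-2H-pyran-2-one | C=C[C@@H]1CC(C)=CC(=O)O1 | intermediate
6 | (2Z,5S)-3-methylhepta-2,6-diene-1,5-diol | OC/C=C(C)\C[C@H](O)C=C | intermediate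
7 | 2,4-dihydroxy-3-methoxybenzaldehyde | COc1c(O)ccc(C=O)c1O | starting material
8 | ethyl (triphenylphosphoranylidene)acetate | CCOC(=O)C=P(c1ccccc1)(c1ccccc1)c1ccccc1 | starting material
9 | ethyl (2E)-3-(2,4-dihydroxy-3-methoxyphenyl)prop-2-enoate (not isolated) | CCOC(=O)/C=C/c1ccc(O)c(OC)c1O | intermediate
10 | ethyl (2Z)-3-(2,4-dihydroxy-3-methoxyphenyl)prop-2-enoate (not isolated) | CCOC(=O)/C=C\c1ccc(O)c(OC)c1O | intermediate
11 | 7-hydroxy-8-methoxy-2H-chromen-2-one (hydrangetin) | COc1c(O)ccc2ccc(=O)oc12 | intermediate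
12 | 7-{[(2Z,5S)-5-hydroxy-3-methylhepta-2,6-dien-1-yl]oxy}-8-methoxy-2H-chromen-2-one | COc1c(OC/C=C(C)\C[C@H](O)C=C)ccc2ccc(=O)oc12 | intermediate
13 | 7-{[(2S,3R)-3-[(2S)-2-hydroxybut-3-en-1-yl]-3-methyloxiran-2-yl]methoxy}-8-methoxy-2H-chromen-2-one | COc1c(OC[C@@H]2O[C@]2(C)C[C@H](O)C=C)ccc2ccc(=O)oc12 | intermediate
14 | 2-methylbut-2-ene | CC=C(C)C | starting material
15 | 7-{[(2S,3R)-3-[(2S)-2-hydroxy-4-methylpent-3-en-1-yl]-3-methyloxiran-2-yl]methoxy}-8-methoxy-2H-chromen-2-one | COc1c(OC[C@@H]2O[C@]2(C)C[C@H](O)C=C(C)C)ccc2ccc(=O)oc12 | target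

**Step count and risks**

Total steps: 7 (two branches: steps 1–3 and step 4, joined in step 5). Longest linear sequence: 6 (steps 1, 2, 3, 5, 6, 7).

The three steps most likely to fail:

Step 2. Acrolein is small and polymerisable and may give low ee or yield in the copper-catalysed aldol. The fallback gives up catalytic enantiocontrol and resolves later. It sets out from 3: a vinylogous Reformatsky reaction with ethyl (E)-4-bromo-3-methylbut-2-enoate and zinc dust (THF, reflux) gives racemic 6-ethenyl-4-methyl-5,6-dihydro-2H-pyran-2-one F1. Reduction with i-Bu2AlH as in step 3 gives racemic (2Z)-3-methylhepta-2,6-diene-1,5-diol F2, and Mitsunobu coupling with 11 as in step 5 gives the racemic ether F3. Sharpless kinetic resolution of F3 (Ti(Oi-Pr)4, (−)-diisopropyl (2S,3S)-tartrate, t-BuOOH 0.6 equiv, 4 Å sieves, CH2Cl2, −20 °C) epoxidises the vinyl group of the 5R enantiomer to the erythro epoxy alcohol F4, which is removed by chromatography. The unreacted 5S enantiomer is compound 12, where the route is rejoined.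

Step 6. The C2′=C3′ olefin is deactivated by the allylic aryloxy group, the face selectivity rests on reagent control alone, and the coumarin lactone sits at pH 10.5. The fallback lets the C5′ oxygen deliver the epoxide oxygen instead of an external chiral oxidant. It sets out from 12: Boc2O/DMAP gives the tert-butyl carbonate F5. IBr (toluene, −85 °C) then triggers 6-exo iodocarbonate cyclisation onto the trisubstituted olefin to give the cyclic iodocarbonate F6, with the vinyl and iodoalkyl groups both equatorial, which is the 1,3-syn relationship needed. K2CO3 in MeOH cleaves the carbonate and the C3′ alkoxide displaces iodide with inversion at C2′ to give 13, where the route is rejoined.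

Step 7. The free allylic alcohol next to the reacting vinyl group may be isomerised to the ethyl ketone by ruthenium hydrides, or turnover may stall. The fallback builds the C6′=C7′ bond by carbonyl olefination instead of metathesis. It sets out from 13: Et3SiCl/imidazole gives the triethylsilyl ether F7. OsO4 (cat.)/NaIO4/2,6-lutidine cleaves the terminal vinyl group (the electron-poor coumarin C3=C4 bond reacts much more slowly) to the α-silyloxy aldehyde F8. Wittig reaction with isopropylidenetriphenylphosphorane (from i-PrPPh3I and KN(SiMe3)2, THF, −78 °C) gives the triethylsilyl ether of the target F9, and Bu4NF buffered with AcOH removes the silyl group to give 15, where the route is rejoined.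

**Further compounds**

F1 | step 2 | racemic 6-ethenyl-4-methyl-5,6-dihydro-2H-pyran-2-one | C=CC1CC(C)=CC(=O)O1
F2 | step 2 | racemic (2Z)-3-methylhepta-2,6-diene-1,5-diol | OC/C=C(C)\CC(O)C=C
F3 | step 2 | racemic 7-{[(2Z)-5-hydroxy-3-methylhepta-2,6-dien-1-yl]oxy}-8-methoxy-2H-chromen-2-one | COc1c(OC/C=C(C)\CC(O)C=C)ccc2ccc(=O)oc12
F4 | step 2 | 7-{[(2Z,5R)-5-hydroxy-3-methyl-5-[(2S)-oxiran-2-yl]pent-2-en-1-yl]oxy}-8-methoxy-2H-chromen-2-one | COc1c(OC/C=C(C)\C[C@@H](O)[C@@H]2CO2)ccc3ccc(=O)oc13
F5 | step 6 | tert-butyl (3S,5Z)-7-[(8-methoxy-2-oxo-2H-chromen-7-yl)oxy]-5-methylhepta-1,5-dien-3-yl carbonate | COc1c(OC/C=C(C)\C[C@H](OC(=O)OC(C)(C)C)C=C)ccc2ccc(=O)oc12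
F6 | step 6 | (4R,6S)-6-ethenyl-4-[(1R)-1-iodo-2-[(8-methoxy-2-oxo-2H-chromen-7-yl)oxy]ethyl]-4-methyl-1,3-dioxan-2-one | COc1c(OC[C@@H](I)[C@@]2(C)C[C@@H](C=C)OC(=O)O2)ccc3ccc(=O)oc13
F7 | step 7 | triethylsilyl ether of 13 at the (2S)-carbinol, 7-{[(2S,3R)-3-methyl-3-[(2S)-2-(triethylsilyloxy)but-3-en-1-yl]oxiran-2-yl]methoxy}-8-methoxy-2H-chromen-2-one | COc1c(OC[C@@H]2O[C@]2(C)C[C@H](O[Si](CC)(CC)CC)C=C)ccc2ccc(=O)oc12
F8 | step 7 | (2S)-3-[(2R,3S)-3-{[(8-methoxy-2-oxo-2H-chromen-7-yl)oxy]methyl}-2-methyloxiran-2-yl]-2-(triethylsilyloxy)propanal | COc1c(OC[C@@H]2O[C@]2(C)C[C@H](O[Si](CC)(CC)CC)C=O)ccc2ccc(=O)oc12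
F9 | step 7 | triethylsilyl ether of 15 at the (2S)-carbinol, 7-{[(2S,3R)-3-methyl-3-[(2S)-4-methyl-2-(triethylsilyloxy)pent-3-en-1-yl]oxiran-2-yl]methoxy}-8-methoxy-2H-chromen-2-one | COc1c(OC[C@@H]2O[C@]2(C)C[C@H](O[Si](CC)(CC)CC)C=C(C)C)ccc2ccc(=O)oc12
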